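**Assumption:** Agehoustin C has no stereocentre, so there is no enantiomer to select and the only stereo-element on the route is the E-alkene of chalcone 19; metal salts or Lewis-acid complexes of a numbered compound that are only protonated on work-up get no number of their own.

**Retrosynthetic overview**
- Target ⇒ its 3'-O-benzyl ether (hydrogenolysis last) ⇒ a 2'-hydroxychalcone; the pyranone ring is the only ring formed, by oxidative cyclisation, and both benzene rings are bought.
- Key C–C disconnection: the chalcone Cα–Cβ bond, made by an intermolecular Claisen–Schmidt aldol condensation of an A-ring acetophenone with a B-ring benzaldehyde.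
- A ring: 2-hydroxy-3,4,5,6-tetramethoxyacetophenone ⇐ 2,3,4,5-tetramethoxyphenol ⇐ two formylation/Baeyer–Villiger rounds from 2,3,4-trimethoxybenzaldehyde.
- B ring: 3-benzyloxy-2,4,5-trimethoxybenzaldehyde ⇐ ortho-formylation and methylation of 2-benzyloxy-3,4-dimethoxyphenol ⇐ ortho-demethylation, benzylation and Baeyer–Villiger of the same 2,3,4-trimethoxybenzaldehyde.

**A-ring fragment**

Step 1
Reactants: 1 2,3,4-trimethoxybenzaldehyde
Product: 3 2,3,4-trimethoxyphenol, via aryl formate 2 (not isolated)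
Conditions: mCPBA (1.2 equiv), CH2Cl2, 0 °C → rt; aq NaHCO3 wash; then K2CO3 (cat.), MeOH, rt
Reagents that add atoms: m-chloroperbenzoic acid (mCPBA), O=C(OO)c1cccc(Cl)c1
Why: Baeyer–Villiger (Dakin-type) oxidation, in which the electron-rich aryl group with ortho/para methoxy donors migrates in preference to H and the labile aryl formate is then methanolysed.

Step 2
Reactants: 3 2,3,4-trimethoxyphenol
Product: 4 1,2,3,4-tetramethoxybenzene
Conditions: MeI, K2CO3, acetone, reflux
Reagents that add atoms: iodomethane, CI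
Why: Williamson O-methylation of an unhindered phenoxide.

Step 3
Reactants: 4 1,2,3,4-tetramethoxybenzene
Product: 6 2,3,4,5-tetramethoxybenzaldehyde, via aryl iminium chloride 5 (not isolated)
Conditions: POCl3, DMF, 0 → 80 °C; then ice/H2O
Reagents that add atoms: N,N-dimethylformamide, CN(C)C=O; water, O
Why: Vilsmeier–Haack formylation of an electron-rich arene whose two free positions are equivalent by symmetry, so only one aldehyde can form.

Step 4
Reactants: 6 2,3,4,5-tetramethoxybenzaldehyde
Product: 8 2,3,4,5-tetramethoxyphenol, via aryl formate 7 (not isolated)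
Conditions: mCPBA (1.2 equiv), CH2Cl2, 0 °C → rt; aq NaHCO3 wash; then K2CO3 (cat.), MeOH, rt
Reagents that add atoms: m-chloroperbenzoic acid (mCPBA), O=C(OO)c1cccc(Cl)c1
Why: Second Baeyer–Villiger oxidation with aryl migration, followed by formate methanolysis, turns the formyl carbon into the fifth ring oxygen.

Step 5
Reactants: 8 2,3,4,5-tetramethoxyphenol
Product: 10 1-(2-hydroxy-3,4,5,6-tetramethoxyphenyl)ethan-1-one, via aryl acetate 9 (not isolated)
Conditions: AcOH, BF3·OEt2 (4 equiv), 90 °C; then H2O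
Reagents that add atoms: acetic acid, CC(=O)O
Why: BF3-mediated O-acetylation and Fries rearrangement (Friedel–Crafts C-acylation) can only go to the single free ring position, which is ortho to the OH, and boron chelation of the o-hydroxy ketone drives it.

**B-ring fragment**

Step 6
Reactants: 1 2,3,4-trimethoxybenzaldehyde
Product: 11 2-hydroxy-3,4-dimethoxybenzaldehyde
Conditions: AlCl3 (1.2 equiv), CH2Cl2, 0 °C → rt; then 1 M HCl
Reagents that add atoms: none
Why: Chelation-controlled Lewis-acid ether cleavage, in which aluminium bound between the carbonyl and the ortho methoxy oxygen removes only that methyl group.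

Step 7
Reactants: 11 2-hydroxy-3,4-dimethoxybenzaldehyde
Product: 12 2-(benzyloxy)-3,4-dimethoxybenzaldehyde
Conditions: BnBr, K2CO3, DMF, 60 °C
Reagents that add atoms: benzyl bromide, BrCc1ccccc1
Why: Williamson benzylation marks this oxygen as the future free 3'-OH of the target.

Step 8
Reactants: 12 2-(benzyloxy)-3,4-dimethoxybenzaldehyde
Product: 14 2-(benzyloxy)-3,4-dimethoxyphenol, via aryl formate 13 (not isolated)
Conditions: mCPBA (1.2 equiv), CH2Cl2, 0 °C → rt; aq NaHCO3 wash; then K2CO3 (cat.), MeOH, rt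
Reagents that add atoms: m-chloroperbenzoic acid (mCPBA), O=C(OO)c1cccc(Cl)c1
Why: Baeyer–Villiger oxidation with migration of the ortho/para-alkoxy-activated aryl group, and the benzyl ether is inert to peracid and to mild methanolysis.

Step 9
Reactants: 14 2-(benzyloxy)-3,4-dimethoxyphenol
Product: 16 3-(benzyloxy)-2-hydroxy-4,5-dimethoxybenzaldehyde, via salicyl alcohol 15 (not isolated)
Conditions: MgCl2 (2 equiv), Et3N (4 equiv), (CH2O)n (6 equiv), MeCN, reflux; then 1 M HCl
Reagents that add atoms: formaldehyde (from paraformaldehyde), C=O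
Why: Magnesium-mediated ortho-formylation (Casnati–Skattebøl) delivers formaldehyde inside the Mg phenoxide chelate to the only free ortho position, and the hydroxymethyl intermediate is oxidised by a second formaldehyde through Oppenauer-type hydride transfer.

Step 10
Reactants: 16 3-(benzyloxy)-2-hydroxy-4,5-dimethoxybenzaldehyde
Product: 17 3-(benzyloxy)-2,4,5-trimethoxybenzaldehyde
Conditions: MeI, K2CO3, DMF, 40 °C
Reagents that add atoms: iodomethane, CI
Why: Williamson O-methylation of the salicylaldehyde phenoxide; the aldehyde has no α-hydrogen and the benzyl ether is base-stable.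

**Coupling and completion**

Step 11
Reactants: 10 1-(2-hydroxy-3,4,5,6-tetramethoxyphenyl)ethan-1-one; 17 3-(benzyloxy)-2,4,5-trimethoxybenzaldehyde
Product: 19 (E)-3-[3-(benzyloxy)-2,4,5-trimethoxyphenyl]-1-(2-hydroxy-3,4,5,6-tetramethoxyphenyl)prop-2-en-1-one, via aldol adduct 18 (not isolated)
Conditions: KOH (50% aq, excess), EtOH, rt, 48 h; then 2 M HCl, 0 °C
Reagents that add atoms: none
Why: Claisen–Schmidt crossed aldol condensation between the only enolisable partner (methyl ketone 10) and non-enolisable aldehyde 17, with E1cB dehydration giving the thermodynamically favoured E-enone; any flavanone formed alongside converges in step 12.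

Step 12
Reactants: 19 (E)-3-[3-(benzyloxy)-2,4,5-trimethoxyphenyl]-1-(2-hydroxy-3,4,5,6-tetramethoxyphenyl)prop-2-en-1-one
Product: 21 2-[3-(benzyloxy)-2,4,5-trimethoxyphenyl]-5,6,7,8-tetramethoxy-4H-chromen-4-one, via flavanone 20 (not isolated)
Conditions: I2 (10 mol %), DMSO, 130 °C, 2 h; aq Na2S2O3 work-up
Reagents that add atoms: none
Why: Iodine-catalysed oxidative cyclisation, in which intramolecular oxa-Michael addition gives the flavanone, α-iodination and HI elimination aromatise the pyranone, and DMSO re-oxidises HI; the flavanone stereocentre is destroyed.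

Step 13
Reactants: 21 2-[3-(benzyloxy)-2,4,5-trimethoxyphenyl]-5,6,7,8-tetramethoxy-4H-chromen-4-one
Product: 22 Agehoustin C, 2-(3-hydroxy-2,4,5-trimethoxyphenyl)-5,6,7,8-tetramethoxy-4H-chromen-4-one
Conditions: H2 (1 atm), 10% Pd/C, EtOAc–MeOH, rt, monitored by TLC
Reagents that add atoms: none
Why: Catalytic hydrogenolysis cleaves the benzylic C–O bond, while the flavone C2=C3 (a vinylogous ester) and the aryl methyl ethers are inert at 1 atm and rt.

**Compound list**
1 | 2,3,4-trimethoxybenzaldehyde | COc1ccc(C=O)c(OC)c1OC | starting material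
2 | 2,3,4-trimethoxyphenyl formate | O=COc1ccc(OC)c(OC)c1OC | intermediate (not isolated)
3 | 2,3,4-trimethoxyphenol | COc1ccc(O)c(OC)c1OC | intermediate
4 | 1,2,3,4-tetramethoxybenzene | COc1ccc(OC)c(OC)c1OC | intermediate
5 | N,N-dimethyl-(2,3,4,5-tetramethoxybenzylidene)iminium chloride | C[N+](C)=Cc1cc(OC)c(OC)c(OC)c1OC.[Cl-] | intermediate (not isolated)
6 | 2,3,4,5-tetramethoxybenzaldehyde | COc1cc(C=O)c(OC)c(OC)c1OC | intermediate
7 | 2,3,4,5-tetramethoxyphenyl formate | O=COc1cc(OC)c(OC)c(OC)c1OC | intermediate (not isolated)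
8 | 2,3,4,5-tetramethoxyphenol | COc1cc(O)c(OC)c(OC)c1OC | intermediate
9 | 2,3,4,5-tetramethoxyphenyl acetate | CC(=O)Oc1cc(OC)c(OC)c(OC)c1OC | intermediate (not isolated)
10 | 1-(2-hydroxy-3,4,5,6-tetramethoxyphenyl)ethan-1-one | CC(=O)c1c(O)c(OC)c(OC)c(OC)c1OC | intermediate
11 | 2-hydroxy-3,4-dimethoxybenzaldehyde | COc1ccc(C=O)c(O)c1OC | intermediate
12 | 2-(benzyloxy)-3,4-dimethoxybenzaldehyde | COc1ccc(C=O)c(OCc2ccccc2)c1OC | intermediate
13 | 2-(benzyloxy)-3,4-dimethoxyphenyl formate | O=COc1ccc(OC)c(OC)c1OCc1ccccc1 | intermediate (not isolated)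
14 | 2-(benzyloxy)-3,4-dimethoxyphenol | COc1ccc(O)c(OCc2ccccc2)c1OC | intermediate
15 | 3-(benzyloxy)-2-hydroxy-4,5-dimethoxybenzyl alcohol (as its magnesium salt) | COc1cc(CO)c(O)c(OCc2ccccc2)c1OC | intermediate (not isolated)
16 | 3-(benzyloxy)-2-hydroxy-4,5-dimethoxybenzaldehyde | COc1cc(C=O)c(O)c(OCc2ccccc2)c1OC | intermediate
17 | 3-(benzyloxy)-2,4,5-trimethoxybenzaldehyde | COc1cc(C=O)c(OC)c(OCc2ccccc2)c1OC | intermediate
18 | 3-[3-(benzyloxy)-2,4,5-trimethoxyphenyl]-3-hydroxy-1-(2-hydroxy-3,4,5,6-tetramethoxyphenyl)propan-1-one (racemic aldol adduct) | COc1cc(C(O)CC(=O)c2c(O)c(OC)c(OC)c(OC)c2OC)c(OC)c(OCc2ccccc2)c1OC | intermediate (not isolated)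
19 | (E)-3-[3-(benzyloxy)-2,4,5-trimethoxyphenyl]-1-(2-hydroxy-3,4,5,6-tetramethoxyphenyl)prop-2-en-1-one | COc1cc(/C=C/C(=O)c2c(O)c(OC)c(OC)c(OC)c2OC)c(OC)c(OCc2ccccc2)c1OC | intermediate
20 | 2-[3-(benzyloxy)-2,4,5-trimethoxyphenyl]-5,6,7,8-tetramethoxychroman-4-one (racemic flavanone) | COc1cc(C2CC(=O)c3c(OC)c(OC)c(OC)c(OC)c3O2)c(OC)c(OCc2ccccc2)c1OC | intermediate (not isolated)
21 | 2-[3-(benzyloxy)-2,4,5-trimethoxyphenyl]-5,6,7,8-tetramethoxy-4H-chromen-4-one | COc1cc(-c2cc(=O)c3c(OC)c(OC)c(OC)c(OC)c3o2)c(OC)c(OCc2ccccc2)c1OC | intermediate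
22 | Agehoustin C, 2-(3-hydroxy-2,4,5-trimethoxyphenyl)-5,6,7,8-tetramethoxy-4H-chromen-4-one (achiral) | COc1cc(-c2cc(=O)c3c(OC)c(OC)c(OC)c(OC)c3o2)c(OC)c(O)c1OC | target

**Totals**
Total step count: 13.
Longest linear sequence: 8 steps (steps 1–5 then 11–13; the B-ring branch, steps 6–10 then 11–13, is equally long).

**Three steps most likely to fail, with fallbacks**

Step 5 (acylation of 8). Hot BF3/AcOH on a pentaoxygenated ring can give partial demethylation or a sluggish Fries step. The fallback sets out from 8 and comes back at 10. Methylate 8 (MeI, K2CO3, acetone) to pentamethoxybenzene F1. Acetylate its single free position under Friedel–Crafts conditions (AcCl, AlCl3, CH2Cl2, 0 °C) to 1-(2,3,4,5,6-pentamethoxyphenyl)ethan-1-one F2. Then remove one of the two symmetry-equivalent ortho methyl groups by chelation-controlled cleavage (BCl3, 1 equiv, CH2Cl2, −78 → 0 °C), which gives 10.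

Step 9 (ortho-formylation of 14). The neighbouring benzyloxy oxygen can tie up magnesium and slow the formaldehyde transfer. The fallback sets out from 14 and comes back at 17, so it bypasses step 10 as well. Brominate 14 at its only free ortho position, which is also para to a methoxy group (NBS, MeCN, −20 °C), to 2-(benzyloxy)-6-bromo-3,4-dimethoxyphenol F3. Methylate the phenol (MeI, K2CO3, DMF) to 3-(benzyloxy)-1-bromo-2,4,5-trimethoxybenzene F4. Bromine–lithium exchange (n-BuLi, THF, −78 °C, faster than benzylic deprotonation) and a DMF quench then give 17.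

Step 11 (Claisen–Schmidt condensation). Ketone 10 is flanked by two ortho substituents and aldehyde 17 is electron-rich and ortho-substituted, so the aldol may stall or give chalcone/flavanone mixtures. The fallback sets out from 17 (used together with 10) and comes back at 21, replacing steps 11 and 12 by an intermolecular Claisen condensation and cyclodehydration. Oxidise 17 (NaClO2, NaH2PO4, 2-methyl-2-butene, t-BuOH/H2O) to 3-(benzyloxy)-2,4,5-trimethoxybenzoic acid F5. Esterify (MeI, K2CO3, DMF) to methyl 3-(benzyloxy)-2,4,5-trimethoxybenzoate F6. Condense F6 with the dilithium phenoxide-enolate of 10 (LiHMDS, 3.2 equiv, THF, −78 °C → rt) to 1-[3-(benzyloxy)-2,4,5-trimethoxyphenyl]-3-(2-hydroxy-3,4,5,6-tetramethoxyphenyl)propane-1,3-dione F7. Cyclodehydrate F7 (cat. TsOH, toluene, reflux) to 21.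

**Further compounds**
F1 | step 5 | pentamethoxybenzene | COc1cc(OC)c(OC)c(OC)c1OC
F2 | step 5 | 1-(2,3,4,5,6-pentamethoxyphenyl)ethan-1-one | CC(=O)c1c(OC)c(OC)c(OC)c(OC)c1OC
F3 | step 9 | 2-(benzyloxy)-6-bromo-3,4-dimethoxyphenol | COc1cc(Br)c(O)c(OCc2ccccc2)c1OC
F4 | step 9 | 3-(benzyloxy)-1-bromo-2,4,5-trimethoxybenzene | COc1cc(Br)c(OC)c(OCc2ccccc2)c1OC
F5 | step 11 | 3-(benzyloxy)-2,4,5-trimethoxybenzoic acid | COc1cc(C(=O)O)c(OC)c(OCc2ccccc2)c1OC
F6 | step 11 | methyl 3-(benzyloxy)-2,4,5-trimethoxybenzoate | COC(=O)c1cc(OC)c(OC)c(OCc2ccccc2)c1OC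
F7 | step 11 | 1-[3-(benzyloxy)-2,4,5-trimethoxyphenyl]-3-(2-hydroxy-3,4,5,6-tetramethoxyphenyl)propane-1,3-dione | COc1cc(C(=O)CC(=O)c2c(O)c(OC)c(OC)c(OC)c2OC)c(OC)c(OCc2ccccc2)c1OC
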